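Retrosynthesis: ring C is cut at C2–C3 and O1–C8a in one stroke, giving the ring-B aldehyde (C2=O1) and a ring-A methyl ketone with fluorine on C8a; next the C8–CH2 bond (aryl bromide + lavandulylzinc), last the Cα–prenyl bond of the side chain.
Forward: (S)-lavandulyl iodide is made in four steps; ring A is made as 3-bromo-2-fluoro-4,6-bis(methoxymethoxy)acetophenone and joined to the side chain by Negishi coupling; ring B comes in as its aldehyde; ring C is closed last and the four methoxymethyl (MOM) ethers are then removed.
Enabling feature: in ring A, C8a is ortho to C4a (which carries the C4 carbonyl) and meta to the oxygens on C5 and C7, so the unit C3–C4(=O)–C4a–C8a(F) is nucleophilic at C3 and electrophilic at C8a and meets the C2=O1 carbonyl of the aldehyde in a formal oxa-[4+2] annulation; the single fluorine also fixes the side chain at C8 and not at C6.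
Stereochemistry: the side-chain centre comes from an oxazolidinone-controlled enolate alkylation and is not touched again; C2 comes from the catalyst-controlled aldol stage of the annulation and is kept because the C2–O1 bond is never broken.

Key step: step 11

Assumption: 5-fluororesorcinol and 2,4-dihydroxy-5-methoxybenzaldehyde are taken as catalogue compounds.

Step 1
Reactants: 1 (S)-4-benzyloxazolidin-2-one; 2 senecioyl chloride (3-methylbut-2-enoyl chloride)
Product: 3 (S)-4-benzyl-3-(3-methylbut-2-enoyl)oxazolidin-2-one
Conditions: n-BuLi, THF, −78 °C; then 2, −78 → 0 °C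
Reagents that add atoms: none
Why: N-acylation of the lithiated oxazolidinone by an acid chloride is the standard entry to N-enoyl auxiliaries and creates no stereocentre.

Step 2
Reactants: 3 (S)-4-benzyl-3-(3-methylbut-2-enoyl)oxazolidin-2-one; 4 prenyl bromide (1-bromo-3-methylbut-2-ene)
Product: 5 (S)-4-benzyl-3-[(2S)-5-methyl-2-(prop-1-en-2-yl)hex-4-enoyl]oxazolidin-2-one
Conditions: NaN(SiMe3)2, THF, −78 °C; then 4, −78 °C; AcOH quench at −78 °C
Reagents that add atoms: none
Why: γ-deprotonation gives the chelated (Z)-dienolate, which in this deconjugative auxiliary-controlled enolate alkylation should react at the α-carbon on the face away from the benzyl group, setting the (2S) centre and creating the isopropenyl group in the same event.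

Step 3
Reactants: 5 (S)-4-benzyl-3-[(2S)-5-methyl-2-(prop-1-en-2-yl)hex-4-enoyl]oxazolidin-2-one
Product: 6 (S)-lavandulol, (2S)-5-methyl-2-(prop-1-en-2-yl)hex-4-en-1-ol
Conditions: LiBH4, THF, 0 °C → rt
Reagents that add atoms: none
Why: reductive cleavage of the N-acyl oxazolidinone with LiBH4 gives the primary alcohol fast enough that the doubly activated α-centre should not epimerise, and it returns the auxiliary.

Step 4
Reactants: 6 (S)-lavandulol
Product: 7 (S)-lavandulyl iodide, (3S)-3-(iodomethyl)-2,6-dimethylhepta-1,5-diene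
Conditions: PPh3, I2, imidazole, CH2Cl2, 0 °C → rt
Reagents that add atoms: iodine, II
Why: Appel-type iodination replaces the primary hydroxyl at the CH2 carbon only, so the neighbouring stereocentre is untouched.

Step 5
Reactants: 8 5-fluororesorcinol (5-fluorobenzene-1,3-diol)
Product: 9 1-(2-fluoro-4,6-dihydroxyphenyl)ethan-1-one
Conditions: AcOH, ZnCl2, 140 °C
Reagents that add atoms: acetic acid, CC(=O)O
Why: Nencki acylation of a resorcinol goes to the carbon ortho to one hydroxyl and para to the other (here the carbon next to fluorine), as in the preparation of resacetophenone.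

Step 6
Reactants: 9 1-(2-fluoro-4,6-dihydroxyphenyl)ethan-1-one
Product: 10 1-[2-fluoro-4,6-bis(methoxymethoxy)phenyl]ethan-1-one
Conditions: NaH, MOMCl, DMF, 0 °C → rt
Reagents that add atoms: chloromethyl methyl ether (MOMCl), COCCl
Why: Williamson-type O-alkylation of both phenoxides (NaH is needed for the hydrogen-bonded ortho hydroxyl) gives acetal ethers that should survive the organometallic, basic and fluoride steps ahead.

Step 7
Reactants: 10 1-[2-fluoro-4,6-bis(methoxymethoxy)phenyl]ethan-1-one
Product: 11 1-[3-bromo-2-fluoro-4,6-bis(methoxymethoxy)phenyl]ethan-1-one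
Conditions: NBS, MeCN, 0 °C → rt
Reagents that add atoms: N-bromosuccinimide, O=C1CCC(=O)N1Br
Why: electrophilic aromatic bromination of a resorcinol diether should take the carbon ortho to one ether and para to the other (C3, next to fluorine) and not the crowded carbon between the two ethers.

Step 8
Reactants: 7 (S)-lavandulyl iodide; 11 1-[3-bromo-2-fluoro-4,6-bis(methoxymethoxy)phenyl]ethan-1-one
Product: 13 1-{2-fluoro-4,6-bis(methoxymethoxy)-3-[(2R)-5-methyl-2-(prop-1-en-2-yl)hex-4-en-1-yl]phenyl}ethan-1-one, via lavandulylzinc iodide 12 (not isolated)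
Conditions: 7, Zn dust, LiCl, THF, 40 °C; then 11, Pd(OAc)2 (2 mol %), CPhos (4 mol %), THF/toluene, rt → 40 °C
Reagents that add atoms: none
Why: Negishi coupling of a primary alkylzinc halide with a di-ortho-substituted aryl bromide under a bulky biarylphosphine (fast reductive elimination, little β-hydride elimination) tolerates the ketone and forms no new stereocentre, the side-chain centre lying β to the metal.

Step 9
Reactants: 14 2,4-dihydroxy-5-methoxybenzaldehyde
Product: 15 5-methoxy-2,4-bis(methoxymethoxy)benzaldehyde
Conditions: NaH, MOMCl, DMF, 0 °C → rt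
Reagents that add atoms: chloromethyl methyl ether (MOMCl), COCCl
Why: Williamson-type O-alkylation of both phenoxides of a non-enolisable aldehyde masks ring B in the same form as ring A, so that one final operation frees all four phenols.

Step 10
Reactants: 13 1-{2-fluoro-4,6-bis(methoxymethoxy)-3-[(2R)-5-methyl-2-(prop-1-en-2-yl)hex-4-en-1-yl]phenyl}ethan-1-one
Product: 16 (1-{2-fluoro-4,6-bis(methoxymethoxy)-3-[(2R)-5-methyl-2-(prop-1-en-2-yl)hex-4-en-1-yl]phenyl}ethenyloxy)trimethylsilane
Conditions: LiN(SiMe3)2, THF, −78 °C; TMSCl, −78 → 0 °C; non-aqueous work-up (pentane, filtration), used crude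
Reagents that add atoms: chlorotrimethylsilane, C[Si](C)(C)Cl
Why: the methyl group is the only enolisable position, so kinetic deprotonation and O-silylation (silyl enol ether formation) should give a single enol silane.

Step 11
Reactants: 16 (1-{2-fluoro-4,6-bis(methoxymethoxy)-3-[(2R)-5-methyl-2-(prop-1-en-2-yl)hex-4-en-1-yl]phenyl}ethenyloxy)trimethylsilane; 15 5-methoxy-2,4-bis(methoxymethoxy)benzaldehyde
Product: 18 (2S)-2-[5-methoxy-2,4-bis(methoxymethoxy)phenyl]-5,7-bis(methoxymethoxy)-8-[(2R)-5-methyl-2-(prop-1-en-2-yl)hex-4-en-1-yl]-2,3-dihydro-4H-chromen-4-one, via silyl aldolate 17 (not isolated)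
Conditions: 15 (1.0 equiv), 16 (1.2 equiv), N-tosyl-(R)-tryptophan-derived B-butyl-1,3,2-oxazaborolidin-5-one (20 mol %), EtCN, −78 °C; then Bu4N[Ph3SiF2] (0.4 equiv), THF, −78 → −20 °C; AcOH quench
Reagents that add atoms: none
Why: Proposed new method: a one-flask formal oxa-[4+2] annulation in which the chiral boron Lewis acid binds aldehyde 15, enol silane 16 attacks its Si face through an open transition state (Mukaiyama aldol) and silyl transfer gives the β-silyloxy ketone 17, which cannot undergo retro-aldol; fluoride then attacks silicon, the oxygen set free adds to C8a, the C4 carbonyl stabilises the Meisenheimer complex, and loss of fluoride closes ring C while the expelled fluoride desilylates the next molecule of 17, so only an initiating amount is needed. The closest known reaction types are the oxazaborolidinone-catalysed enantioselective Mukaiyama aldol of aryl methyl ketone trimethylsilyl enol ethers with aromatic aldehydes, the fluoride-catalysed etherification of aryl fluorides with silyl ethers, and the ring-closing SNAr of o-fluoroaryl ketones by a tethered heteroatom nucleophile. Ring C closes by addition–elimination at an aromatic carbon through a six-membered transition state (formally 6-exo-trig on C8a=C8, the charge being relayed through C4a into the C4 carbonyl, which the forming ring holds coplanar with ring A). The only new stereocentre, C2, is set in the aldol stage by the catalyst (the (R)-tryptophan-derived antipode is proposed for Si-face attack and is exchanged for its mirror image if a trial aldol shows the opposite sense) and survives ring closure because the C2–O1 bond is never broken. The step needs enantiofacial control (catalyst), closure at C8a and not at C5 (fluoride is by far the better leaving group than methoxymethoxide), and closure faster than retro-aldol or β-elimination of the transient alkoxide (secured by the silyl cap that is lifted only at the moment of closure, low temperature, the unimolecular six-membered closure, and the meta placement of the C5 and C7 oxygens, which leaves C8a electrophilic).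

Step 12
Reactants: 18 (2S)-2-[5-methoxy-2,4-bis(methoxymethoxy)phenyl]-5,7-bis(methoxymethoxy)-8-[(2R)-5-methyl-2-(prop-1-en-2-yl)hex-4-en-1-yl]-2,3-dihydro-4H-chromen-4-one
Product: 19 (2S)-2-(2,4-dihydroxy-5-methoxyphenyl)-5,7-dihydroxy-8-[(2R)-5-methyl-2-(prop-1-en-2-yl)hex-4-en-1-yl]-2,3-dihydro-4H-chromen-4-one
Conditions: 3 M HCl (aq), MeOH/THF, rt → 40 °C, NaHCO3 quench
Reagents that add atoms: none
Why: acid-catalysed acetal exchange with methanol (MOM ether cleavage) is the usual unmasking of prenylated polyphenols and should be mild enough to spare the two side-chain alkenes and the C2 centre, which epimerises under base and not under dilute acid.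

Compound list
1 | (S)-4-benzyloxazolidin-2-one | O=C1OC[C@H](Cc2ccccc2)N1 | starting material
2 | 3-methylbut-2-enoyl chloride (senecioyl chloride) | CC(C)=CC(=O)Cl | starting material
3 | (S)-4-benzyl-3-(3-methylbut-2-enoyl)oxazolidin-2-one | CC(C)=CC(=O)N1[C@@H](Cc2ccccc2)COC1=O | intermediate
4 | 1-bromo-3-methylbut-2-ene (prenyl bromide) | CC(C)=CCBr | starting material
5 | (S)-4-benzyl-3-[(2S)-5-methyl-2-(prop-1-en-2-yl)hex-4-enoyl]oxazolidin-2-one | C=C(C)[C@H](CC=C(C)C)C(=O)N1[C@@H](Cc2ccccc2)COC1=O | intermediate
6 | (2S)-5-methyl-2-(prop-1-en-2-yl)hex-4-en-1-ol, (S)-lavandulol | C=C(C)[C@H](CC=C(C)C)CO | intermediate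
7 | (3S)-3-(iodomethyl)-2,6-dimethylhepta-1,5-diene, (S)-lavandulyl iodide | C=C(C)[C@H](CC=C(C)C)CI | intermediate
8 | 5-fluorobenzene-1,3-diol (5-fluororesorcinol) | Oc1cc(O)cc(F)c1 | starting material
9 | 1-(2-fluoro-4,6-dihydroxyphenyl)ethan-1-one | CC(=O)c1c(O)cc(O)cc1F | intermediate
10 | 1-[2-fluoro-4,6-bis(methoxymethoxy)phenyl]ethan-1-one | CC(=O)c1c(OCOC)cc(OCOC)cc1F | intermediate
11 | 1-[3-bromo-2-fluoro-4,6-bis(methoxymethoxy)phenyl]ethan-1-one | CC(=O)c1c(OCOC)cc(OCOC)c(Br)c1F | intermediate
12 | [(2S)-5-methyl-2-(prop-1-en-2-yl)hex-4-en-1-yl]zinc iodide (LiCl complex, formed in the flask) | C=C(C)[C@H](CC=C(C)C)C[Zn]I | intermediate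
13 | 1-{2-fluoro-4,6-bis(methoxymethoxy)-3-[(2R)-5-methyl-2-(prop-1-en-2-yl)hex-4-en-1-yl]phenyl}ethan-1-one | C=C(C)[C@H](CC=C(C)C)Cc1c(OCOC)cc(OCOC)c(C(C)=O)c1F | intermediate
14 | 2,4-dihydroxy-5-methoxybenzaldehyde | COc1cc(C=O)c(O)cc1O | starting material
15 | 5-methoxy-2,4-bis(methoxymethoxy)benzaldehyde | COCOc1cc(OCOC)c(OC)cc1C=O | intermediate
16 | (1-{2-fluoro-4,6-bis(methoxymethoxy)-3-[(2R)-5-methyl-2-(prop-1-en-2-yl)hex-4-en-1-yl]phenyl}ethenyloxy)trimethylsilane | C=C(C)[C@H](CC=C(C)C)Cc1c(OCOC)cc(OCOC)c(C(=C)O[Si](C)(C)C)c1F | intermediate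
17 | (3S)-1-{2-fluoro-4,6-bis(methoxymethoxy)-3-[(2R)-5-methyl-2-(prop-1-en-2-yl)hex-4-en-1-yl]phenyl}-3-[5-methoxy-2,4-bis(methoxymethoxy)phenyl]-3-(trimethylsilyloxy)propan-1-one (formed in the flask) | C=C(C)[C@H](CC=C(C)C)Cc1c(OCOC)cc(OCOC)c(C(=O)C[C@H](O[Si](C)(C)C)c2cc(OC)c(OCOC)cc2OCOC)c1F | intermediate
18 | (2S)-2-[5-methoxy-2,4-bis(methoxymethoxy)phenyl]-5,7-bis(methoxymethoxy)-8-[(2R)-5-methyl-2-(prop-1-en-2-yl)hex-4-en-1-yl]-2,3-dihydro-4H-chromen-4-one | C=C(C)[C@H](CC=C(C)C)Cc1c(OCOC)cc(OCOC)c2c1O[C@H](c1cc(OC)c(OCOC)cc1OCOC)CC2=O | intermediate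
19 | (2S)-2-(2,4-dihydroxy-5-methoxyphenyl)-5,7-dihydroxy-8-[(2R)-5-methyl-2-(prop-1-en-2-yl)hex-4-en-1-yl]-2,3-dihydro-4H-chromen-4-one (CNP0323048.1) | C=C(C)[C@H](CC=C(C)C)Cc1c(O)cc(O)c2c1O[C@H](c1cc(OC)c(O)cc1O)CC2=O | target

Total step count: 12. Longest linear sequence: 8 steps (1, 2, 3, 4, 8, 10, 11, 12).

Steps most likely to fail

Step 11. The aldol stage may be slow or weakly face-selective with this electron-rich, ortho-substituted aldehyde. In the fluoride stage, retro-aldol cleavage or β-elimination of the transient alkoxide, or base-induced opening and reclosure of ring C, may erode the configuration at C2. The fallback uses known chemistry in two separate operations and runs from 13 and 15 back to 18. A diisopinocampheylboron-mediated aldol of 13 with 15 (chlorodiisopinocampheylborane of the antipode that attacks the Si face, Et3N, Et2O, −78 °C, non-oxidative work-up) gives the β-hydroxy ketone F1. F1 is then closed by ring-forming SNAr with KN(SiMe3)2 in THF at −78 → −30 °C to give 18.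

Step 8. Oxidative addition into the electron-rich C–Br bond flanked by fluorine and an ether may be slow. β-Hydride elimination and reinsertion at the alkylpalladium stage may scramble the side-chain centre, and the homoallylic radical on the zinc surface may undergo a vinyl shift. The fallback runs from 7 and 11 back to 13. Iodine–lithium exchange of 7 with t-BuLi (2 equiv, Et2O/pentane, −78 °C) gives the alkyllithium F2 without a long-lived radical. B-Methoxy-9-borabicyclo[3.3.1]nonane converts it into the lithium borate F3. B-alkyl Suzuki–Miyaura coupling of F3 with 11 (PdCl2(dppf), K3PO4 aq., DMF, rt) gives 13.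

Step 12. Protic acid may add the freed C7 hydroxyl across the isopropenyl group (chroman formation), hydrate or hydrochlorinate the alkenes, or leave the non-chelated acetals partly in place. The fallback runs from 18 back to 19. TMSOTf and 2,2′-bipyridyl in MeCN at 0 °C exchange the aryl MOM ethers for aryl trimethylsilyl ethers without protic acid, giving the tetrakis(trimethylsilyl) ether F4. F4 is hydrolysed with pH 7 buffer in THF to 19.

Further compounds
F1 | step 11 | (3S)-1-{2-fluoro-4,6-bis(methoxymethoxy)-3-[(2R)-5-methyl-2-(prop-1-en-2-yl)hex-4-en-1-yl]phenyl}-3-hydroxy-3-[5-methoxy-2,4-bis(methoxymethoxy)phenyl]propan-1-one | C=C(C)[C@H](CC=C(C)C)Cc1c(OCOC)cc(OCOC)c(C(=O)C[C@H](O)c2cc(OC)c(OCOC)cc2OCOC)c1F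
F2 | step 8 | [(2S)-5-methyl-2-(prop-1-en-2-yl)hex-4-en-1-yl]lithium | C=C(C)[C@H](CC=C(C)C)C[Li]
F3 | step 8 | lithium 9-methoxy-9-[(2S)-5-methyl-2-(prop-1-en-2-yl)hex-4-en-1-yl]-9-borabicyclo[3.3.1]nonan-9-uide | [Li+].C=C(C)[C@H](CC=C(C)C)C[B-]1(OC)C2CCCC1CCC2
F4 | step 12 | (2S)-2-[5-methoxy-2,4-bis(trimethylsilyloxy)phenyl]-8-[(2R)-5-methyl-2-(prop-1-en-2-yl)hex-4-en-1-yl]-5,7-bis(trimethylsilyloxy)-2,3-dihydro-4H-chromen-4-one | C=C(C)[C@H](CC=C(C)C)Cc1c(O[Si](C)(C)C)cc(O[Si](C)(C)C)c2c1O[C@H](c1cc(OC)c(O[Si](C)(C)C)cc1O[Si](C)(C)C)CC2=O
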